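The meeting opened on a pitfall: a straight line of Q against time, stretched over the longer tank, promises more Q than the charge holds, so the chair asked that the end state be named before any pace.

| flask | D | X | remark | time |
|---|---|---|---|---|
| ash | 0.094 M | 47 µM | run made earlier |  |
| larch | 0.094 M | 31 µM | run made earlier |  |
| cedar | 0.094 M | 70 µM | run made earlier |  |
| midnight | 0.094 M (fed, over 20.0 h) | 47 µM | a stirred flask in which D is dosed at a steady rate over 20.0 h without added volume, worked up at 20 h | 20 h |
| dusk | 0.094 M | 47 µM | everything together in a closed stirred flask, run for 20 h | 20 h |
| autumn | 0.094 M | 47 µM | one stirred flow tank at steady state, fed with the mixture as stated, mean residence time 60.0 h |  |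
| spring | 0.094 M | 47 µM | one stirred flow tank at steady state, fed with the mixture as stated, mean residence time 20 h |  |

| run | time / h | Q / % |
|---|---|---|
| ash | 1.50 | 4.1 |
| ash | 3.00 | 7.7 |
| ash | 6.00 | 13.1 |
| ash | 10.0 | 22.0 |
| ash | 20.0 | 42.8 |
| larch | 2.00 | 3.0 |
| larch | 4.00 | 6.4 |
| larch | 6.00 | 8.6 |
| larch | 12.0 | 18.0 |
| larch | 25.0 | 35.1 |
| cedar | 5.00 | 16.0 |
| cedar | 10.0 | 31.7 |
| cedar | 15.0 | 47.9 |
| cedar | 20.0 | 59.6 |
| cedar | 25.0 | 72.5 |

(standard deviation of a reading: 0.5 percentage points)

- the stated concentrations are those of everything mixed, before any reaction; amounts are the same in each set-up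
- the feed brings no volume worth counting
- the earlier runs were made in a closed, stirred flask
- a reading or a percentage of Q counts all its forms, free or not

* the set-up with the highest amount of Q at the outlet or at the end, in percent of the D put in ("none" if the first two lie within 2 percentage points) (midnight / dusk / autumn / spring / none)
* amount of Q at the outlet or at the end, in percent of the D put in, midnight
* amount of Q at the outlet or at the end, in percent of the D put in, dusk
* amount of Q at the outlet or at the end, in percent of the D put in, autumn
* amount of Q at the outlet or at the end, in percent of the D put in, spring

The chair took the end state, as a working assumption, to be the charge turned to Q, since cedar was still climbing at its last reading, 72.5 % at 25.0 h against 59.6 % at 20.0 h. For the pace, the second speaker pointed to the near-straight stretch, close to zero order in D in the usual term, and read from ash 46.7 h: this clearing time, the hours the X of ash needs to put the whole charge through at its own pace, is reading time over fraction of the charge turned to Q. Scaled inversely with X to the amount in ash, larch gave 47.0 h and cedar, at 10.0 h, gave 47.0 h.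

The second speaker then committed to ceilings rather than figures, each being a set-up's time over the clearing time, which is 0.428 of the charge for midnight, dusk and spring, while for autumn the quotient, 1.28, passes the charge. Midnight was placed below its ceiling, because it starts from a flask without D, even though its feed of 0.0500 h⁻¹ then outruns the catalyst's 0.0214 h⁻¹. Autumn was placed first, because it equals the other ceilings at a third of the clearing pace, and any pace above that carries it past them.

The forecast's author, who gave figures where the second speaker gave ceilings, put midnight at 37 %, dusk at 43 %, autumn at 87 % and spring at 41 %, saying “Autumn is clearly best, simply because of its longer residence time”.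

The flasks gave 31.5 % in midnight, 42.2 % in dusk, 77.4 % in autumn and 39.4 % in spring, so autumn leads.

    D + Q ⇌ J, settled at all times (K = 3.50 M⁻¹)
    G → X + Q (k = 0.890 min⁻¹)
    Q → L (k = 7.50 × 10⁻⁷ min⁻¹)
    D + X ⇌ G (K = 630 M⁻¹, k = 54.0 M⁻¹ min⁻¹)

At autumn's outlet 18.1 % of the D charged still stood as D, and its Q over its residence time is a pace of 0.0129 h⁻¹, or 0.603 of the clearing pace. Midnight reached 0.736 of its ceiling. The neighbour of midnight with X at 2.8 × 10⁻⁵ M has, scaled by X, a clearing time of 78.4 h, and the same share of that ceiling comes to 18.8 % of the D put in, while that neighbour flask gave 19.6 % of Q.

The earlier runs and the new flask were computed with made-up constants, noise included.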